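**Retrosynthetic overview**
- Feature: on ring A, the ring oxygen O1 (on C8a) and the carbonyl carbon C4 (on C4a) sit on neighbouring carbons, and the C5 oxygen is on the carbon next to C4a. This contiguous O / acyl / O-alkyl array is what forms when an oxygen nucleophile and an acyl group add across a 3-alkoxybenzyne.
- Last disconnection: the 5-, 2'- and 5'-hydroxyls come from benzyl ethers by hydrogenolysis.
- Key disconnection: O1–C8a, C4a–C4 and O1–C2 are cut together. This gives 3-benzyloxy-5-methoxybenzyne (from its 2-silylaryl triflate) and the ring B arylpropiolic acid. Rings A and B are bought as arenes, and ring C is the only ring formed.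
- Silyl triflate: from 5-methoxyresorcinol by iodination between the two hydroxyls, monobenzylation, O-silylation, then iodine–lithium exchange, retro-Brook shift and triflation.
- Acid: from 2,3-dimethoxyphenol through the para-quinone, the hydroquinone, its dibenzyl ether and the mono-iodide, which is coupled with propiolic acid.

Key step: step 10

Assumption: 5-methoxyresorcinol, benzyl bromide, 2,3-dimethoxyphenol and propiolic acid are taken as commercial; the target has no stereocentre, so no step has to set configuration.

Remark: silicon is not introduced by carbamate-directed lithiation of a 3-benzyloxy-5-methoxyphenol derivative, because that arene has two ortho sites that each lie between two oxygens, plus an acidic benzylic C–H. The halogen that later becomes silicon is instead placed on the symmetric diol, where the site between both hydroxyls is unique.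

**Step 1**
Reactants: 1 5-methoxyresorcinol
Product: 2 2-iodo-5-methoxybenzene-1,3-diol
Conditions: I2 (1.0 equiv), NaHCO3 (1.1 equiv), H2O/THF, 0 °C → rt
Reagents that add atoms: iodine, [I][I]
Why: Electrophilic aromatic iodination in aqueous hydrogen carbonate, the conditions under which resorcinol and its 5-substituted derivatives take iodine at C2 between the two hydroxyls, should give the symmetric iodide and so fix the future C–Si carbon (C4a of the flavone) before the two oxygens are differentiated.

**Step 2**
Reactants: 2 2-iodo-5-methoxybenzene-1,3-diol, 3 benzyl bromide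
Product: 4 3-(benzyloxy)-2-iodo-5-methoxyphenol
Conditions: BnBr (1.0 equiv), K2CO3 (1.1 equiv), acetone, rt → 40 °C
Reagents that add atoms: benzyl bromide 3, BrCc1ccccc1
Why: Williamson ether synthesis with one equivalent of halide on a diol whose hydroxyls are equivalent, so only the degree of alkylation and not its site needs control, and bis-ether and recovered diol are separated by chromatography.

**Step 3**
Reactants: 4 3-(benzyloxy)-2-iodo-5-methoxyphenol
Product: 5 [3-(benzyloxy)-2-iodo-5-methoxyphenoxy](trimethyl)silane
Conditions: HMDS, THF, reflux; evaporate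
Reagents that add atoms: hexamethyldisilazane, C[Si](C)(C)N[Si](C)(C)C
Why: O-silylation of the phenol with hexamethyldisilazane runs under neutral conditions with ammonia as the only by-product, which spares the acid-sensitive C–I bond and the benzyl ether, and evaporation should give material fit for the next step.

**Step 4**
Reactants: 5 [3-(benzyloxy)-2-iodo-5-methoxyphenoxy](trimethyl)silane
Product: 8 3-(benzyloxy)-5-methoxy-2-(trimethylsilyl)phenyl trifluoromethanesulfonate, via aryllithium 6 (not isolated), via lithium silylphenoxide 7 (not isolated)
Conditions: n-BuLi (1.1 equiv), THF, −100 → −80 °C; then Tf2O (1.2 equiv), −100 → −80 °C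
Reagents that add atoms: trifluoromethanesulfonic anhydride, O=S(=O)(OS(=O)(=O)C(F)(F)F)C(F)(F)F
Why: Iodine–lithium exchange at −100 °C is faster than benzylic deprotonation, aryllithium 6 takes the silyl group from the neighbouring oxygen in a retro-Brook 1,3-shift, and the released phenoxide 7 is sulfonylated by Tf2O, which is the standard passage from an ortho-halophenol to an ortho-silylaryl triflate.

**Step 5**
Reactants: 9 2,3-dimethoxyphenol
Product: 10 2,3-dimethoxy-1,4-benzoquinone
Conditions: (KSO3)2NO (2.2 equiv), KH2PO4 buffer, H2O/acetone, 0 °C → rt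
Reagents that add atoms: potassium nitrosodisulfonate, [K+].[K+].[O]N(S(=O)(=O)[O-])S(=O)(=O)[O-]
Why: Teuber oxidation, in which the nitroxyl radical removes the phenolic hydrogen and a second equivalent delivers oxygen to the free para carbon, so a phenol with an open para position should give the 1,4-quinone.

**Step 6**
Reactants: 10 2,3-dimethoxy-1,4-benzoquinone
Product: 11 2,3-dimethoxybenzene-1,4-diol
Conditions: Na2S2O4, H2O/Et2O, rt
Reagents that add atoms: none
Why: Two-electron reduction of the quinone by dithionite in a two-phase system is fast and leaves the methoxy groups alone, and the air-sensitive hydroquinone is carried on at once.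

**Step 7**
Reactants: 11 2,3-dimethoxybenzene-1,4-diol, 3 benzyl bromide
Product: 12 1,4-bis(benzyloxy)-2,3-dimethoxybenzene
Conditions: BnBr (2.4 equiv), K2CO3, DMF, N2, 50 °C
Reagents that add atoms: benzyl bromide 3, BrCc1ccccc1
Why: Double Williamson ether synthesis under nitrogen caps both phenols of the symmetric hydroquinone and ends its sensitivity to air.

**Step 8**
Reactants: 12 1,4-bis(benzyloxy)-2,3-dimethoxybenzene
Product: 13 1,4-bis(benzyloxy)-5-iodo-2,3-dimethoxybenzene
Conditions: NIS (1.05 equiv), CF3CO2H (cat.), MeCN, 0 °C → rt, dark
Reagents that add atoms: N-iodosuccinimide, O=C1CCC(=O)N1I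
Why: Electrophilic aromatic iodination with acid-activated N-iodosuccinimide goes to the tetraalkoxy ring, which is far more electron-rich than the benzyl phenyl rings and has two equivalent free positions, and the first iodine slows a second substitution.

**Step 9**
Reactants: 13 1,4-bis(benzyloxy)-5-iodo-2,3-dimethoxybenzene, 14 propiolic acid
Product: 15 3-[2,5-bis(benzyloxy)-3,4-dimethoxyphenyl]prop-2-ynoic acid
Conditions: Pd(PPh3)4 (5 mol %), DBU (2.5 equiv), DMSO, 35 °C; then aq HCl
Reagents that add atoms: propiolic acid 14, C#CC(=O)O
Why: Copper-free Sonogashira-type coupling of an aryl iodide with propiolic acid in the presence of DBU, in which zerovalent palladium inserts into the C–I bond and the terminal C–H is coupled at a temperature too low for decarboxylation of the alkynoic acid.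

**Step 10**
Reactants: 8 3-(benzyloxy)-5-methoxy-2-(trimethylsilyl)phenyl trifluoromethanesulfonate, 15 3-[2,5-bis(benzyloxy)-3,4-dimethoxyphenyl]prop-2-ynoic acid
Product: 19 5-(benzyloxy)-2-[2,5-bis(benzyloxy)-3,4-dimethoxyphenyl]-7-methoxy-4H-chromen-4-one, via cesium propiolate 16 (not isolated), via benzyne 17 (not isolated), via hydroxyaryl ynone 18 (not isolated)
Conditions: 15, CsF (4 equiv), THF (about 0.02 M), rt, 30 min; then 8 (1.5 equiv), sealed tube, 125 °C
Reagents that add atoms: none
Why: CsF first converts acid 15 into carboxylate 16, then attacks the silicon of 8 so that triflate is expelled and aryne 17 is released slowly into the dilute solution. The carboxylate oxygen bonds to the aryne terminus meta to the benzyloxy group (future C8a), because the inductively withdrawing C5 oxygen distorts the triple bond to make that terminus the more linear and electrophilic one and places the developing charge on C4a next to it; the 7-methoxy group, one position further off, has little influence. The C4a aryl anion then adds to the adjacent ester carbonyl through a strained four-membered alkoxide that opens with O-to-C acyl transfer (an anionic Fries-type shift), which gives the phenoxide of ynone 18 and makes O1–C8a and C4a–C4 in one event. This phenoxide closes ring C by 6-endo-dig oxa-Michael addition at C2, the electrophilic β-carbon of the polarized ynone, in preference to 5-exo-dig attack at the α-carbon, and the proton that began on the acid ends at C3. The closest known reaction type is the fluoride-induced insertion of arynes into the C–O bond of carboxylic acids in hot THF, which with arylpropiolic acids continues to flavones. No stereocentre is formed, and the selectivity still needed, acyl transfer ahead of protonation of the aryl anion, is served by the aprotic solvent, the high dilution and the prior conversion of the acid into its salt.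

**Step 11**
Reactants: 19 5-(benzyloxy)-2-[2,5-bis(benzyloxy)-3,4-dimethoxyphenyl]-7-methoxy-4H-chromen-4-one
Product: 20 2-(2,5-dihydroxy-3,4-dimethoxyphenyl)-5-hydroxy-7-methoxy-4H-chromen-4-one (CNP0170944.0)
Conditions: H2 (1 atm), Pd/C (10 %), THF/MeOH, rt; work-up under argon
Reagents that add atoms: none
Why: Catalytic hydrogenolysis cleaves the three benzylic C–O bonds at atmospheric pressure and leaves the methyl ethers and the vinylogous-ester C2–C3 double bond of the flavone, while the inert work-up protects the ring B hydroquinone from air.

**Compound list**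
1 | 5-methoxyresorcinol | COc1cc(O)cc(O)c1 | starting material
2 | 2-iodo-5-methoxybenzene-1,3-diol | Ic1c(O)cc(OC)cc1O | intermediate
3 | benzyl bromide | BrCc1ccccc1 | starting material
4 | 3-(benzyloxy)-2-iodo-5-methoxyphenol | Ic1c(O)cc(OC)cc1OCc1ccccc1 | intermediate
5 | [3-(benzyloxy)-2-iodo-5-methoxyphenoxy](trimethyl)silane | Ic1c(O[Si](C)(C)C)cc(OC)cc1OCc1ccccc1 | intermediate
6 | [2-(benzyloxy)-4-methoxy-6-(trimethylsilyloxy)phenyl]lithium | [Li]c1c(O[Si](C)(C)C)cc(OC)cc1OCc1ccccc1 | intermediate
7 | lithium 3-(benzyloxy)-5-methoxy-2-(trimethylsilyl)phenolate | [Li+].[O-]c1cc(OC)cc(OCc2ccccc2)c1[Si](C)(C)C | intermediate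
8 | 3-(benzyloxy)-5-methoxy-2-(trimethylsilyl)phenyl trifluoromethanesulfonate | COc1cc(OCc2ccccc2)c([Si](C)(C)C)c(OS(=O)(=O)C(F)(F)F)c1 | intermediate
9 | 2,3-dimethoxyphenol | COc1cccc(O)c1OC | starting material
10 | 2,3-dimethoxy-1,4-benzoquinone | COC1=C(OC)C(=O)C=CC1=O | intermediate
11 | 2,3-dimethoxybenzene-1,4-diol | COc1c(O)ccc(O)c1OC | intermediate
12 | 1,4-bis(benzyloxy)-2,3-dimethoxybenzene | COc1c(OCc2ccccc2)ccc(OCc2ccccc2)c1OC | intermediate
13 | 1,4-bis(benzyloxy)-5-iodo-2,3-dimethoxybenzene | Ic1cc(OCc2ccccc2)c(OC)c(OC)c1OCc1ccccc1 | intermediate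
14 | propiolic acid | C#CC(=O)O | starting material
15 | 3-[2,5-bis(benzyloxy)-3,4-dimethoxyphenyl]prop-2-ynoic acid | OC(=O)C#Cc1cc(OCc2ccccc2)c(OC)c(OC)c1OCc1ccccc1 | intermediate
16 | cesium 3-[2,5-bis(benzyloxy)-3,4-dimethoxyphenyl]prop-2-ynoate | [Cs+].[O-]C(=O)C#Cc1cc(OCc2ccccc2)c(OC)c(OC)c1OCc1ccccc1 | intermediate
17 | 3-(benzyloxy)-5-methoxybenzyne (3-(benzyloxy)-5-methoxy-1,2-didehydrobenzene) | COC1=CC#CC(OCc2ccccc2)=C1 | intermediate
18 | 1-[2-(benzyloxy)-6-hydroxy-4-methoxyphenyl]-3-[2,5-bis(benzyloxy)-3,4-dimethoxyphenyl]prop-2-yn-1-one (present as its cesium phenoxide) | COc1cc(O)c(C(=O)C#Cc2cc(OCc3ccccc3)c(OC)c(OC)c2OCc2ccccc2)c(OCc2ccccc2)c1 | intermediate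
19 | 5-(benzyloxy)-2-[2,5-bis(benzyloxy)-3,4-dimethoxyphenyl]-7-methoxy-4H-chromen-4-one | COc1cc(OCc2ccccc2)c2c(=O)cc(-c3cc(OCc4ccccc4)c(OC)c(OC)c3OCc3ccccc3)oc2c1 | intermediate
20 | 2-(2,5-dihydroxy-3,4-dimethoxyphenyl)-5-hydroxy-7-methoxy-4H-chromen-4-one | COc1cc(O)c2c(=O)cc(-c3cc(O)c(OC)c(OC)c3O)oc2c1 | target

**Step count**
- Total step count: 11.
- Longest linear sequence: 7 steps (steps 5 to 11). The ring A branch (steps 1 to 4) joins at step 10.

**Steps most likely to fail**

1. **Step 10.**
   - What may go wrong:
     - Proton transfer to the C4a aryl anion may outrun acyl transfer, so the sequence stops at plain O-arylation.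
     - The cesium propiolate may lose CO2 at 125 °C.
     - The acid may protodesilylate 8 before fluoride acts.
     - The phenoxide may close in the 5-exo mode.
   - Fallback: a carbonylative annulation, in which a C–I bond rather than aryne polarization defines C4a.
     - It sets out from iodophenol 4 and acid 15.
     - Acid 15 is protodecarboxylated (CuCl cat., Et3N, MeCN, 60 °C) to 1,4-bis(benzyloxy)-5-ethynyl-2,3-dimethoxybenzene F1.
     - 4 and F1 are then heated under CO with PdCl2(dppf) in Et2NH (120 °C). This is a carbonylative Sonogashira coupling that forms ynone 18 in the flask.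
     - The amine then mediates the 6-endo closure, and the route is rejoined at 19.

2. **Step 1.**
   - What may go wrong:
     - Iodine may enter at C4 beside the methoxy group.
     - A second iodination of this very electron-rich ring may occur.
     - Iodine may migrate if the medium turns acidic.
   - Fallback: directed ortho-metalation on a symmetric substrate. It sets out from 1 and comes back at 2.
     - Compound 1 is carbamoylated (Et2NCOCl, K2CO3, MeCN, reflux) to 5-methoxy-1,3-phenylene bis(diethylcarbamate) F2.
     - s-BuLi/TMEDA in THF at −78 °C removes the proton between the two carbamates, the strongest cooperative directing pair on the ring. This gives [2,6-bis(diethylcarbamoyloxy)-4-methoxyphenyl]lithium F3.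
     - An I2 quench gives 2-iodo-5-methoxy-1,3-phenylene bis(diethylcarbamate) F4.
     - NaOH in refluxing EtOH removes both carbamates to give 2.

3. **Step 9.**
   - What may go wrong:
     - The propiolate may lose CO2 under palladium catalysis, and a second arylation would then follow.
     - Oxidative addition may be slow at the electron-rich, ortho-substituted C–I bond, and heating cannot cure this while a carboxyl group is present.
   - Fallback: the carboxyl carbon is introduced only after the coupling. It sets out from 13 and comes back at 15.
     - Sonogashira coupling of 13 with ethynyltrimethylsilane (PdCl2(PPh3)2, CuI, Et3N, THF, 60 °C) gives {[2,5-bis(benzyloxy)-3,4-dimethoxyphenyl]ethynyl}(trimethyl)silane F5.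
     - Fluoride-mediated carboxylation of the alkynylsilane (CsF, CO2 at 1 atm, DMSO, rt) gives cesium salt 16.
     - Acidification of 16 gives 15.

**Further compounds**
F1 | step 10 | 1,4-bis(benzyloxy)-5-ethynyl-2,3-dimethoxybenzene | C#Cc1cc(OCc2ccccc2)c(OC)c(OC)c1OCc1ccccc1
F2 | step 1 | 5-methoxy-1,3-phenylene bis(diethylcarbamate) | CCN(CC)C(=O)Oc1cc(OC)cc(OC(=O)N(CC)CC)c1
F3 | step 1 | [2,6-bis(diethylcarbamoyloxy)-4-methoxyphenyl]lithium | [Li]c1c(OC(=O)N(CC)CC)cc(OC)cc1OC(=O)N(CC)CC
F4 | step 1 | 2-iodo-5-methoxy-1,3-phenylene bis(diethylcarbamate) | Ic1c(OC(=O)N(CC)CC)cc(OC)cc1OC(=O)N(CC)CC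
F5 | step 9 | {[2,5-bis(benzyloxy)-3,4-dimethoxyphenyl]ethynyl}(trimethyl)silane | C[Si](C)(C)C#Cc1cc(OCc2ccccc2)c(OC)c(OC)c1OCc1ccccc1
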